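**Retrosynthetic overview**

1. The ester C–O bond is cut last (Yamaguchi) into bicyclic alcohol 14 and dienoic acid 21; the ring-A alkene (chloranil) and the α′-hydroxyl (Rubottom, anti to the angular methyl) are late oxidations of a plain octalone ester.
2. Side chain: both stereocentres come from one enzymatic dynamic reduction of ethyl 2-methylacetoacetate, followed by a vinylogous Horner–Wadsworth–Emmons olefination.
3. Ring A is cut at the two bonds on either side of the CH(O)–CH(CH3) pair (carbinol carbon to ring-alkene CH, and CH(CH3) to quaternary C(CH3)). This is a formal [4+2] of racemic 4-methyl-3-vinylcyclohex-2-enone with (E)-1-nitropropene under a chiral primary amine; the nitro group is a traceless stand-in for the ester oxygen (Nef, then axial-selective hydride).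
4. Enabling feature: the dienone C(=O)–CH=C(ring fusion)–CH=CH runs from ring B into ring A and ends next to the carbinol carbon, while the other ring-fusion atom, the quaternary C(CH3), is γ to the same carbonyl. One amine catalyst can therefore make the γ-carbon a planar dienamine nucleophile (the racemate converges) and the vinyl terminus an iminium electrophile.
5. Ring order: ring B is bought (3-ethoxycyclohexenone); ring A is closed in the key step.

Key step: step 5

Assumption: the cinchona-derived amine in step 5 is used as the pseudo-enantiomer that delivers the (4aR) series.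

**Route**

Step 1
Reactants: 1 3-ethoxycyclohex-2-en-1-one
Product: 2 (±)-3-ethoxy-6-methylcyclohex-2-en-1-one
Conditions: LiN(i-Pr)2, THF, −78 °C; then MeI, −78 → 0 °C
Reagents that add atoms: iodomethane, CI
Why: Kinetic α′-deprotonation of the vinylogous ester and C-methylation (Stork–Danheiser alkylation) should give 2; the new stereocenter is formed racemic, which is acceptable because step 5 planarises it.

Step 2
Reactants: 2 (±)-3-ethoxy-6-methylcyclohex-2-en-1-one
Product: 4 (±)-4-methyl-3-vinylcyclohex-2-en-1-one, via tertiary allylic alkoxide 3 (not isolated)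
Conditions: CH2=CHMgBr, THF, 0 °C; then 1 M HCl, rt
Reagents that add atoms: vinylmagnesium bromide, C=C[Mg]Br; water, O
Why: 1,2-Addition to the vinylogous ester and acid-promoted hydrolysis with allylic transposition (Stork–Danheiser enone synthesis) should move the carbonyl to the former ethoxy carbon, which places the methyl-bearing carbon γ to the new enone and the vinyl group on its β-carbon.

Step 3
Reactants: 5 nitromethane; 6 acetaldehyde
Product: 7 (±)-1-nitropropan-2-ol
Conditions: Et3N (10 mol %), THF, 0 °C → rt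
Reagents that add atoms: none
Why: Base-catalysed Henry (nitroaldol) addition; the racemic carbinol center is removed in step 4.

Step 4
Reactants: 7 (±)-1-nitropropan-2-ol
Product: 9 (E)-1-nitroprop-1-ene, via mesylate 8 (not isolated)
Conditions: MeSO2Cl, Et3N, CH2Cl2, 0 °C
Reagents that add atoms: none
Why: Mesylation and E1cB elimination of the β-nitro mesylate should give the conjugated (E)-nitroalkene, the thermodynamically favoured isomer.

Step 5
Reactants: 4 (±)-4-methyl-3-vinylcyclohex-2-en-1-one; 9 (E)-1-nitroprop-1-ene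
Product: 11 (4aR,5R,6R)-4a,5-dimethyl-6-nitro-4,4a,5,6,7,8-hexahydronaphthalen-2(3H)-one, via Michael adduct 10 (not isolated)
Conditions: 9-amino-9-deoxy-epi-quinine or 9-amino-9-deoxy-epi-quinidine (20 mol %, the one that leads to the 4aR series), 2-fluorobenzoic acid (40 mol %), toluene, 40 °C
Reagents that add atoms: none
Why: Proposed new method: the primary amine condenses with racemic 4 to an iminium ion whose γ-deprotonation gives the extended dienamine, in which the methyl-bearing γ-carbon is planar, so both enantiomers of 4 converge; this carbon adds to the β-carbon of 9 (first bond), the nitronate so formed adds to the vinyl terminus of the vinylogous iminium ion (second bond), and hydrolysis releases 11 and the catalyst. The closest known reactions are the amine-catalysed Diels–Alder (double Michael) reaction of enones with nitroalkenes and the γ-selective dienamine Michael additions and iminium 1,6-additions of β-substituted and β-vinyl cyclohexenones under cinchona primary amines; new is their combination into one [4+2] annulation that creates a quaternary γ-carbon. Ring A is closed by a 6-endo-trig 1,6-Michael addition, overall a stepwise [4+2] of the 1-vinylcyclohexene diene unit with the nitroalkene. The quaternary centre is set by the catalyst (the quinuclidinium holds the nitro group by hydrogen bonding on one face of the dienamine), the CH(CH3) centre by the compact endo-like approach that puts the nitro group under the iminium π-system and the methyl group outside, hence cis to the angular methyl, and the nitro-bearing centre settles equatorial and is erased in step 6. The step needs γ- over α/α′-attack and 1,6- over 1,2-closure: the α- and α′-Michael adducts and the aza-Henry closure are reversible under amine/acid catalysis, whereas the vinyl group on the β-carbon offers the only closure that restores the conjugated enone, which drains the equilibria into 11.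

Step 6
Reactants: 11 (4aR,5R,6R)-4a,5-dimethyl-6-nitro-4,4a,5,6,7,8-hexahydronaphthalen-2(3H)-one
Product: 13 (4aR,5R)-4a,5-dimethyl-4,4a,7,8-tetrahydronaphthalene-2,6(3H,5H)-dione, via potassium nitronate 12 (not isolated)
Conditions: KOt-Bu, THF, 0 °C; then dimethyldioxirane, acetone, 0 °C
Reagents that add atoms: dimethyldioxirane, CC1(C)OO1
Why: Oxidative Nef reaction: the dioxirane cleaves the C=N bond of the nitronate to the ketone under neutral conditions, so the enone and the methyl-bearing stereocenter next to the new carbonyl should survive.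

Step 7
Reactants: 13 (4aR,5R)-4a,5-dimethyl-4,4a,7,8-tetrahydronaphthalene-2,6(3H,5H)-dione
Product: 14 (4aR,5R,6S)-6-hydroxy-4a,5-dimethyl-4,4a,5,6,7,8-hexahydronaphthalen-2(3H)-one
Conditions: LiBH(s-Bu)3, THF, −78 °C; then H2O
Reagents that add atoms: none
Why: The bulky borohydride should reduce the saturated ketone chemoselectively (the β,β-disubstituted enone is inert at −78 °C) from the equatorial direction, away from the axial angular methyl group, which gives the axial alcohol cis to both methyl groups (substrate-controlled 1,2-reduction).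

Step 8
Reactants: 15 ethyl 2-methyl-3-oxobutanoate (racemic)
Product: 16 ethyl (2R,3S)-3-hydroxy-2-methylbutanoate
Conditions: ketoreductase ((2R,3S)-selective), NADP+ (cat.), i-PrOH, phosphate buffer pH 7, 30 °C
Reagents that add atoms: none
Why: Enzymatic dynamic reductive kinetic resolution: the α-center of the β-keto ester racemises through its enol while the ketoreductase reduces only one enantiomer from one carbonyl face, which sets both stereocenters of the syn hydroxy ester.

Step 9
Reactants: 16 ethyl (2R,3S)-3-hydroxy-2-methylbutanoate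
Product: 17 ethyl (2R,3S)-3-[(tert-butyldimethylsilyl)oxy]-2-methylbutanoate
Conditions: t-BuMe2SiCl, imidazole, DMF, rt
Reagents that add atoms: tert-butyldimethylsilyl chloride, CC(C)(C)[Si](C)(C)Cl
Why: Standard silylation of the secondary alcohol; no stereocenter is touched.

Step 10
Reactants: 17 ethyl (2R,3S)-3-[(tert-butyldimethylsilyl)oxy]-2-methylbutanoate
Product: 18 (2R,3S)-3-[(tert-butyldimethylsilyl)oxy]-2-methylbutanal
Conditions: i-Bu2AlH, CH2Cl2, −78 °C; then aq. potassium sodium tartrate
Reagents that add atoms: none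
Why: Partial reduction of the ester through the tetrahedral aluminium hemiacetal that is stable at −78 °C; the aldehyde is used at once to keep its α-stereocenter.

Step 11
Reactants: 18 (2R,3S)-3-[(tert-butyldimethylsilyl)oxy]-2-methylbutanal; 19 ethyl (E)-4-(diethoxyphosphoryl)but-2-enoate
Product: 20 ethyl (2E,4E,6S,7S)-7-[(tert-butyldimethylsilyl)oxy]-6-methylocta-2,4-dienoate
Conditions: LiN(SiMe3)2, THF, −78 → 0 °C
Reagents that add atoms: none
Why: Vinylogous Horner–Wadsworth–Emmons olefination with the stabilised allylic phosphonate should give the (2E,4E)-dienoate (thermodynamic E-selectivity for the new bond, existing E bond retained).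

Step 12
Reactants: 20 ethyl (2E,4E,6S,7S)-7-[(tert-butyldimethylsilyl)oxy]-6-methylocta-2,4-dienoate
Product: 21 (2E,4E,6S,7S)-7-[(tert-butyldimethylsilyl)oxy]-6-methylocta-2,4-dienoic acid
Conditions: LiOH, THF/MeOH/H2O, rt; then 1 M HCl to pH 3
Reagents that add atoms: lithium hydroxide, [Li+].[OH-]
Why: Saponification of the unhindered ethyl ester; the secondary silyl ether and the diene geometry are stable to LiOH at room temperature.

Step 13
Reactants: 14 (4aR,5R,6S)-6-hydroxy-4a,5-dimethyl-4,4a,5,6,7,8-hexahydronaphthalen-2(3H)-one; 21 (2E,4E,6S,7S)-7-[(tert-butyldimethylsilyl)oxy]-6-methylocta-2,4-dienoic acid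
Product: 23 (1R,2S,8aR)-1,8a-dimethyl-6-oxo-1,2,3,4,6,7,8,8a-octahydronaphthalen-2-yl (2E,4E,6S,7S)-7-[(tert-butyldimethylsilyl)oxy]-6-methylocta-2,4-dienoate, via mixed anhydride 22 (not isolated)
Conditions: 2,4,6-Cl3C6H2COCl, Et3N, THF, rt; then 14, DMAP, toluene, 40 °C
Reagents that add atoms: none
Why: Yamaguchi esterification: DMAP attacks the mixed anhydride at the dienoyl carbonyl and the acylpyridinium acylates the hindered axial alcohol, whose C–O bond is not touched, so its configuration is retained.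

Step 14
Reactants: 23 (1R,2S,8aR)-1,8a-dimethyl-6-oxo-1,2,3,4,6,7,8,8a-octahydronaphthalen-2-yl (2E,4E,6S,7S)-7-[(tert-butyldimethylsilyl)oxy]-6-methylocta-2,4-dienoate
Product: 24 (1R,2S,8aR)-1,8a-dimethyl-6-oxo-1,2,6,7,8,8a-hexahydronaphthalen-2-yl (2E,4E,6S,7S)-7-[(tert-butyldimethylsilyl)oxy]-6-methylocta-2,4-dienoate
Conditions: chloranil (tetrachloro-1,4-benzoquinone), t-BuOH, reflux
Reagents that add atoms: none
Why: Chloranil dehydrogenation of a 4-en-3-one type enone to the linear dienone: hydride is abstracted from the δ-CH2 of the extended dienol, the known selectivity of this quinone, so conjugation is extended into ring A and not toward the α′-side.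

Step 15
Reactants: 24 (1R,2S,8aR)-1,8a-dimethyl-6-oxo-1,2,6,7,8,8a-hexahydronaphthalen-2-yl (2E,4E,6S,7S)-7-[(tert-butyldimethylsilyl)oxy]-6-methylocta-2,4-dienoate
Product: 26 (1R,2S,7R,8aR)-1,8a-dimethyl-6-oxo-7-[(trimethylsilyl)oxy]-1,2,6,7,8,8a-hexahydronaphthalen-2-yl (2E,4E,6S,7S)-7-[(tert-butyldimethylsilyl)oxy]-6-methylocta-2,4-dienoate, via silyl enol ether 25 (not isolated)
Conditions: LiN(SiMe3)2, Me3SiCl, THF, −78 °C; then dimethyldioxirane, acetone/CH2Cl2, −78 → 0 °C
Reagents that add atoms: chlorotrimethylsilane, C[Si](C)(C)Cl; dimethyldioxirane, CC1(C)OO1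
Why: Rubottom oxidation: kinetic α′-enolisation with in situ silylation gives the cross-conjugated silyl enol ether, the dioxirane epoxidises it on the face anti to the axial angular methyl group, and 1,4-silyl migration then gives the α-silyloxy ketone with the oxygen trans to that methyl group.

Step 16
Reactants: 26 (1R,2S,7R,8aR)-1,8a-dimethyl-6-oxo-7-[(trimethylsilyl)oxy]-1,2,6,7,8,8a-hexahydronaphthalen-2-yl (2E,4E,6S,7S)-7-[(tert-butyldimethylsilyl)oxy]-6-methylocta-2,4-dienoate
Product: 27 (1R,2S,7R,8aR)-7-hydroxy-1,8a-dimethyl-6-oxo-1,2,6,7,8,8a-hexahydronaphthalen-2-yl (2E,4E,6S,7S)-7-hydroxy-6-methylocta-2,4-dienoate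
Conditions: HF·pyridine, pyridine, THF, 0 °C → rt
Reagents that add atoms: none
Why: Fluoride-mediated cleavage of both silyl ethers under buffered, non-basic conditions that should leave the α-ketol, the dienone and the dienoate untouched; no stereocenter is affected.

**Compound list**

1 | 3-ethoxycyclohex-2-en-1-one | CCOC1=CC(=O)CCC1 | starting material
2 | (±)-3-ethoxy-6-methylcyclohex-2-en-1-one | CCOC1=CC(=O)C(C)CC1 | intermediate
3 | bromomagnesium (±)-3-ethoxy-6-methyl-1-vinylcyclohex-2-en-1-olate (tertiary allylic alkoxide) | CCOC1=CC(O[Mg]Br)(C=C)C(C)CC1 | intermediate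
4 | (±)-4-methyl-3-vinylcyclohex-2-en-1-one | C=CC1=CC(=O)CCC1C | intermediate
5 | nitromethane | C[N+](=O)[O-] | starting material
6 | acetaldehyde | CC=O | starting material
7 | (±)-1-nitropropan-2-ol | CC(O)C[N+](=O)[O-] | intermediate
8 | (±)-1-nitropropan-2-yl methanesulfonate (mesylate) | CC(OS(C)(=O)=O)C[N+](=O)[O-] | intermediate
9 | (E)-1-nitroprop-1-ene | C/C=C/[N+](=O)[O-] | intermediate
10 | (4R)-4-methyl-4-[(2R)-1-nitropropan-2-yl]-3-vinylcyclohex-2-en-1-one (Michael adduct, drawn free of the catalyst) | C=CC1=CC(=O)CC[C@]1(C)[C@@H](C)C[N+](=O)[O-] | intermediate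
11 | (4aR,5R,6R)-4a,5-dimethyl-6-nitro-4,4a,5,6,7,8-hexahydronaphthalen-2(3H)-one | [O-][N+](=O)[C@@H]1CCC2=CC(=O)CC[C@]2(C)[C@H]1C | intermediate
12 | potassium nitronate of 11 | [K+].[O-][N+]([O-])=C1CCC2=CC(=O)CC[C@]2(C)[C@H]1C | intermediate
13 | (4aR,5R)-4a,5-dimethyl-4,4a,7,8-tetrahydronaphthalene-2,6(3H,5H)-dione | O=C1CCC2=CC(=O)CC[C@]2(C)[C@H]1C | intermediate
14 | (4aR,5R,6S)-6-hydroxy-4a,5-dimethyl-4,4a,5,6,7,8-hexahydronaphthalen-2(3H)-one | O[C@H]1CCC2=CC(=O)CC[C@]2(C)[C@H]1C | intermediate
15 | ethyl 2-methyl-3-oxobutanoate (racemic) | CCOC(=O)C(C)C(C)=O | starting material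
16 | ethyl (2R,3S)-3-hydroxy-2-methylbutanoate | C[C@H](O)[C@@H](C)C(=O)OCC | intermediate
17 | ethyl (2R,3S)-3-[(tert-butyldimethylsilyl)oxy]-2-methylbutanoate | C[C@H](O[Si](C)(C)C(C)(C)C)[C@@H](C)C(=O)OCC | intermediate
18 | (2R,3S)-3-[(tert-butyldimethylsilyl)oxy]-2-methylbutanal | C[C@H](O[Si](C)(C)C(C)(C)C)[C@@H](C)C=O | intermediate
19 | ethyl (E)-4-(diethoxyphosphoryl)but-2-enoate | CCOC(=O)/C=C/CP(=O)(OCC)OCC | starting material
20 | ethyl (2E,4E,6S,7S)-7-[(tert-butyldimethylsilyl)oxy]-6-methylocta-2,4-dienoate | C[C@H](O[Si](C)(C)C(C)(C)C)[C@@H](C)/C=C/C=C/C(=O)OCC | intermediate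
21 | (2E,4E,6S,7S)-7-[(tert-butyldimethylsilyl)oxy]-6-methylocta-2,4-dienoic acid | C[C@H](O[Si](C)(C)C(C)(C)C)[C@@H](C)/C=C/C=C/C(=O)O | intermediate
22 | (2E,4E,6S,7S)-7-[(tert-butyldimethylsilyl)oxy]-6-methylocta-2,4-dienoic 2,4,6-trichlorobenzoic anhydride (mixed anhydride) | C[C@H](O[Si](C)(C)C(C)(C)C)[C@@H](C)/C=C/C=C/C(=O)OC(=O)c1c(Cl)cc(Cl)cc1Cl | intermediate
23 | (1R,2S,8aR)-1,8a-dimethyl-6-oxo-1,2,3,4,6,7,8,8a-octahydronaphthalen-2-yl (2E,4E,6S,7S)-7-[(tert-butyldimethylsilyl)oxy]-6-methylocta-2,4-dienoate | C[C@H](O[Si](C)(C)C(C)(C)C)[C@@H](C)/C=C/C=C/C(=O)O[C@H]1CCC2=CC(=O)CC[C@]2(C)[C@H]1C | intermediate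
24 | (1R,2S,8aR)-1,8a-dimethyl-6-oxo-1,2,6,7,8,8a-hexahydronaphthalen-2-yl (2E,4E,6S,7S)-7-[(tert-butyldimethylsilyl)oxy]-6-methylocta-2,4-dienoate | C[C@H](O[Si](C)(C)C(C)(C)C)[C@@H](C)/C=C/C=C/C(=O)O[C@H]1C=CC2=CC(=O)CC[C@]2(C)[C@H]1C | intermediate
25 | (1R,2S,8aR)-1,8a-dimethyl-6-[(trimethylsilyl)oxy]-1,2,8,8a-tetrahydronaphthalen-2-yl (2E,4E,6S,7S)-7-[(tert-butyldimethylsilyl)oxy]-6-methylocta-2,4-dienoate (silyl enol ether) | C[C@H](O[Si](C)(C)C(C)(C)C)[C@@H](C)/C=C/C=C/C(=O)O[C@H]1C=CC2=CC(O[Si](C)(C)C)=CC[C@]2(C)[C@H]1C | intermediate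
26 | (1R,2S,7R,8aR)-1,8a-dimethyl-6-oxo-7-[(trimethylsilyl)oxy]-1,2,6,7,8,8a-hexahydronaphthalen-2-yl (2E,4E,6S,7S)-7-[(tert-butyldimethylsilyl)oxy]-6-methylocta-2,4-dienoate | C[C@H](O[Si](C)(C)C(C)(C)C)[C@@H](C)/C=C/C=C/C(=O)O[C@H]1C=CC2=CC(=O)[C@H](O[Si](C)(C)C)C[C@]2(C)[C@H]1C | intermediate
27 | (1R,2S,7R,8aR)-7-hydroxy-1,8a-dimethyl-6-oxo-1,2,6,7,8,8a-hexahydronaphthalen-2-yl (2E,4E,6S,7S)-7-hydroxy-6-methylocta-2,4-dienoate | C[C@H](O)[C@@H](C)/C=C/C=C/C(=O)O[C@H]1C=CC2=CC(=O)[C@H](O)C[C@]2(C)[C@H]1C | target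

**Step count**

Total: 16 steps. Longest linear sequence: 9 steps (1, 2, 5, 6, 7, 13, 14, 15, 16; the side-chain branch 8–12 followed by 13–16 is equally long).

**Steps most likely to fail**

Step 5 (Proposed new method). The annulation may go astray by enamine formation on the α′-side (leading to a bridged bicyclo[2.2.2]octanone), by slow formation of the quaternary carbon, or by poor facial control. The fallback uses known chemistry, sets out from 4 and comes back at 13. Enone 4 is silylated (i-Pr3SiOTf, Et3N) to the achiral silyl dienol ether triisopropyl[(4-methyl-3-vinylcyclohexa-1,3-dien-1-yl)oxy]silane F1. An enantioselective Lewis acid-catalysed Diels–Alder reaction with (E)-but-2-enal, catalysed by (S)-3,3-diphenyl-1-(o-tolyl)tetrahydro-1H,3H-pyrrolo[1,2-c][1,3,2]oxazaborole activated with (CF3SO2)2NH in CH2Cl2 at −78 °C, should give the endo adduct (1S,2R,8aR)-1,8a-dimethyl-6-[(triisopropylsilyl)oxy]-1,2,3,7,8,8a-hexahydronaphthalene-2-carbaldehyde F2. Aqueous CF3CO2H hydrolyses the dienol ether to (1S,2R,8aR)-1,8a-dimethyl-6-oxo-1,2,3,4,6,7,8,8a-octahydronaphthalene-2-carbaldehyde F3. Oxidative deformylation (Cu(OAc)2, 2,2′-bipyridine, DABCO, O2, DMF) then gives diketone 13.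

Step 15. Enolisation may occur at the wrong site (vinylogous deprotonation at the ester-bearing carbon, or attack of the amide base on the dienoate), or the epoxidation may lack facial selectivity. The fallback sets out from 24 and comes back at 27. Radical α′-acetoxylation with Mn(OAc)3 (benzene, reflux) should give the equatorial acetate (1R,2S,7R,8aR)-7-acetoxy-1,8a-dimethyl-6-oxo-1,2,6,7,8,8a-hexahydronaphthalen-2-yl (2E,4E,6S,7S)-7-[(tert-butyldimethylsilyl)oxy]-6-methylocta-2,4-dienoate F4. The activated α-keto acetate is removed selectively by K2CO3-catalysed methanolysis at 0 °C to give (1R,2S,7R,8aR)-7-hydroxy-1,8a-dimethyl-6-oxo-1,2,6,7,8,8a-hexahydronaphthalen-2-yl (2E,4E,6S,7S)-7-[(tert-butyldimethylsilyl)oxy]-6-methylocta-2,4-dienoate F5. HF·pyridine then gives 27.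

Step 14. Hydride abstraction next to the acyloxy-bearing carbon may be sluggish, and over-oxidation or elimination of the allylic ester may compete. The fallback sets out from 23 and comes back at 24. Radical allylic bromination at the γ-CH2 of the enone (N-bromosuccinimide, AIBN, PhCF3, 80 °C) should give (1R,2S,8aR)-4-bromo-1,8a-dimethyl-6-oxo-1,2,3,4,6,7,8,8a-octahydronaphthalen-2-yl (2E,4E,6S,7S)-7-[(tert-butyldimethylsilyl)oxy]-6-methylocta-2,4-dienoate F6 as a mixture of epimers at the bromine-bearing carbon. Dehydrobromination (Li2CO3, LiBr, DMF, 100 °C) then gives 24.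

**Further compounds**

F1 | step 5 | triisopropyl[(4-methyl-3-vinylcyclohexa-1,3-dien-1-yl)oxy]silane | C=CC1=C(C)CCC(O[Si](C(C)C)(C(C)C)C(C)C)=C1
F2 | step 5 | (1S,2R,8aR)-1,8a-dimethyl-6-[(triisopropylsilyl)oxy]-1,2,3,7,8,8a-hexahydronaphthalene-2-carbaldehyde | O=C[C@@H]1CC=C2C=C(O[Si](C(C)C)(C(C)C)C(C)C)CC[C@]2(C)[C@H]1C
F3 | step 5 | (1S,2R,8aR)-1,8a-dimethyl-6-oxo-1,2,3,4,6,7,8,8a-octahydronaphthalene-2-carbaldehyde | O=C[C@@H]1CCC2=CC(=O)CC[C@]2(C)[C@H]1C
F4 | step 15 | (1R,2S,7R,8aR)-7-acetoxy-1,8a-dimethyl-6-oxo-1,2,6,7,8,8a-hexahydronaphthalen-2-yl (2E,4E,6S,7S)-7-[(tert-butyldimethylsilyl)oxy]-6-methylocta-2,4-dienoate | C[C@H](O[Si](C)(C)C(C)(C)C)[C@@H](C)/C=C/C=C/C(=O)O[C@H]1C=CC2=CC(=O)[C@H](OC(C)=O)C[C@]2(C)[C@H]1C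
F5 | step 15 | (1R,2S,7R,8aR)-7-hydroxy-1,8a-dimethyl-6-oxo-1,2,6,7,8,8a-hexahydronaphthalen-2-yl (2E,4E,6S,7S)-7-[(tert-butyldimethylsilyl)oxy]-6-methylocta-2,4-dienoate | C[C@H](O[Si](C)(C)C(C)(C)C)[C@@H](C)/C=C/C=C/C(=O)O[C@H]1C=CC2=CC(=O)[C@H](O)C[C@]2(C)[C@H]1C
F6 | step 14 | (1R,2S,8aR)-4-bromo-1,8a-dimethyl-6-oxo-1,2,3,4,6,7,8,8a-octahydronaphthalen-2-yl (2E,4E,6S,7S)-7-[(tert-butyldimethylsilyl)oxy]-6-methylocta-2,4-dienoate (epimers at the C–Br carbon) | C[C@H](O[Si](C)(C)C(C)(C)C)[C@@H](C)/C=C/C=C/C(=O)O[C@H]1CC(Br)C2=CC(=O)CC[C@]2(C)[C@H]1C
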